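At early times the red flask was already past the part I could watch: by the first sample, at 4.00 h, its substrate read 0%.

in all of them: substrate 43 mM; gas phase 1.5 mM (held); catalyst 86 µM

|  | temperature | remark | time |
|---|---|---|---|
| red | 70 °C | the very flask that is asked about, followed so far |  |
| blue | 76 °C | run made earlier |  |
| flask | 70 °C |  | 4.0 d |

| run | time / h | target / % | substrate / % |
|---|---|---|---|
| red | 4.00 | 23.4 | 0 |
| red | 12.0 | 23.2 | 0.6 |
| red | 20.0 | 23.8 | 0 |
| red | 30.0 | 23.1 | 0 |
| red | 50.0 | 23.4 | 0 |
| red | 60.0 | 23.5 | 0 |
| red | 72.0 | 23.2 | 0 |
| blue | 4.00 | 29.0 | 0 |
| blue | 12.0 | 27.9 | 0.1 |
| blue | 20.0 | 28.3 | 0.2 |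
| blue | 30.0 | 29.1 | 0 |
| blue | 50.0 | 28.6 | 0.2 |
| blue | 60.0 | 28.3 | 0 |
| blue | 72.0 | 28.8 | 0 |

(each reading ± 0.3 percentage points)

- target that was removed still counts
- the analysis behind the earlier runs scatters by 0.3 percentage points, standard deviation
- at the start none of the gas phase is in solution
- additions bring no volume worth counting

- south-east: at 4.0 d take out 90% of the target then present, then wait 50 h
- south-west: at 4.0 d add catalyst, 100% of the amount charged, then wait 50 h
- north-west: at 4.0 d raise the temperature by 20 K, then wait 50 h
- east: change nothing and wait 50 h more

* target, in percent of the substrate first charged, at 4.0 d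
* the remedy with the largest gain of target, or "none" below 2 percentage points (south-east / south-west / north-west / east / none)
* target present, with what was taken out counted in, in percent of the substrate first charged, after south-east
* target present, with what was taken out counted in, in percent of the substrate first charged, after north-west

My first question was what the flat target meant. The red readings averaged 23.4% and the blue ones 28.6%, a gap of 5.2 percentage points against a scatter of 0.3 points, so the plateau moved with temperature. Red read 3.28 and blue 2.50 for the quantity I carried, the split: the part of the charged substrate not found as target over the part found as target.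

My second question was whether the split was a choice made while substrate lasted or a balance still held afterwards, which is thermodynamic control. The flat readings fit both, so this was a wager, and I committed to the balance.

The third question was what each remedy then gave. I let the split shrink by the same factor per kelvin as from red to blue, so in my reckoning the rise of 20 K gave a split of 1.33 and 43.0% target. After 90% of the target is taken out, I expected what remained to divide again at 70 °C, giving 39.5% with the removed target counted in. I expected no gain from catalyst or waiting, and in my reckoning north-west gave more target than south-east.

The forecast gave 23.4% at 4.0 d, 23.4% after south-east, 23.4% after north-west, and best none, holding that “the simpler reading is a fixed selectivity split”. It differed from my reckoning on the remedies.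

The flask gave 23.3%, then 39.3% after south-east and 43.4% after north-west, with best north-west.

    gas phase ⇌ dissolved gas, rate k1*(csat - [dissolved gas]) (kL = 0.280 min⁻¹)
    dissolved gas → decomposed reagent (k = 0.00820 min⁻¹, Ea = 101 kJ mol⁻¹)
    target + catalyst ⇌ isomer of the product + catalyst, rate k3*[catalyst]*[target] forward; the back reaction follows from the equilibrium constant (K = 3.30, k = 1500 M⁻¹ min⁻¹, Ea = 39.0 kJ mol⁻¹, ΔH = −48.0 kJ mol⁻¹)
    substrate + dissolved gas + catalyst → catalyst + target (k = 21000 M⁻² s⁻¹, Ea = 31.0 kJ mol⁻¹)
    (constants at 70 °C)

The relaxation half-life of target and isomer of the product, both ways together, was 0.0687 h at 96.0 h, far shorter than the 4.0 d, and the flask then held 76.7% isomer of the product to 23.3% target, a split of 3.29 from its 23.3% target. Carried to the neighbour flask at 85 °C, the red-to-blue factor gave a split of 1.66, so 37.6% target, and that neighbour flask ended with 38.0% target.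

The numbers in the tables are simulated from invented constants, noise included.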